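**Retrosynthetic overview**

1. Target 26 ← 25 by BCl3 removal of the B4 isopropyl group ← aldehyde 23 + pyranone 4 by reductive Knoevenagel alkylation (bond from C3 of ring A through CH2 to B1).
2. 23 ← dioxolane 22 ← insertion of the aryne from silylaryl triflate 18 (triflate on B5, SiMe3 on B6) into the C–O bond of (R)-2-methylbutanoic acid 19. 18 ← 4-hydroxy-2-methoxybenzaldehyde 5 through the B5 bromide, the B5 phenol, its N-isopropyl carbamate and ortho-silylation at B6.
3. Feature carrying the strategy: in ring B (B1 CH2 bridge, B2 OMe, B3 H, B4 OH, B5 acyl, B6 OH) the acyl carbon B5 and the hydroxyl carbon B6 are adjacent. B5 has the oxygen-bearing B4 on its other side and B6 has only the carbon-bearing B1, so a B5–B6 aryne flanked by a B4 alkoxy group takes the carboxylate oxygen at B6 and the acyl carbon at B5.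
4. Design choices: ring A is attached after the aryne step and B1 is a dioxolane during it. A pyranone on a B1–CH2 arm would put its C2 carbonyl oxygen (or a freed 4-oxygen) at six-ring distance from aryne carbon B6, and it is also an aryne diene. B4 is an isopropyl ether, which BCl3 cleaves beside the B2 methyl ether; a B4 methyl ether would have no chelation handle once the B6 hydroxyl binds the ketone.
5. Rings: ring A is formed in step 1, ring B is bought; the key step closes no ring.

Key step: step 9

Assumption: (R)-2-methylbutanoic acid 19 is used in high enantiomeric purity and is the only source of the stereocentre, so the enantiomeric purity should be checked after steps 9 and 12.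

**Route**

Step 1
Reactants: 1 pentan-3-one; 2 malonyl dichloride
Product: 4 6-ethyl-4-hydroxy-5-methyl-2H-pyran-2-one, via 4-methyl-3,5-dioxoheptanoyl chloride 3 (not isolated)
Conditions: neat 1 (excess), rt to 50 °C, HCl swept out with N2; crystallisation
Reagents that add atoms: none
Why: The enol of the symmetric ketone is C-acylated by one acid chloride and the resulting 1,3-diketone enol closes onto the second acid chloride (ketone–malonyl dichloride pyranone annulation; C-acylation then enol lactonisation), which fixes ethyl at C6 and methyl at C5 of ring A without any regiochemical choice.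

Step 2
Reactants: 5 4-hydroxy-2-methoxybenzaldehyde
Product: 6 2-methoxy-4-(propan-2-yloxy)benzaldehyde
Conditions: 2-bromopropane, K2CO3, DMF, 60 °C
Reagents that add atoms: 2-bromopropane, CC(C)Br
Why: Williamson ether synthesis on the only phenol, whose acidity is raised by the para formyl group, installs the B4 isopropyl ether that later steers the aryne and is removable by BCl3 beside a methyl ether.

Step 3
Reactants: 6 2-methoxy-4-(propan-2-yloxy)benzaldehyde
Product: 7 5-bromo-2-methoxy-4-(propan-2-yloxy)benzaldehyde
Conditions: N-bromosuccinimide, MeCN, rt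
Reagents that add atoms: N-bromosuccinimide, O=C1CCC(=O)N1Br
Why: Electrophilic aromatic bromination goes to B5, which is para to the B2 methoxy group, ortho to the B4 isopropoxy group and meta to the formyl group, whereas B3 is shielded between two alkoxy groups, as in the bromination of 2,4-dimethoxybenzaldehyde.

Step 4
Reactants: 7 5-bromo-2-methoxy-4-(propan-2-yloxy)benzaldehyde
Product: 8 2-[5-bromo-2-methoxy-4-(propan-2-yloxy)phenyl]-1,3-dioxolane
Conditions: ethylene glycol, TsOH·H2O (cat.), toluene, reflux, Dean–Stark
Reagents that add atoms: ethylene glycol, OCCO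
Why: Acid-catalysed acetalisation with azeotropic removal of water masks the aldehyde as a dioxolane that tolerates the organolithium, base and fluoride steps that follow and later serves as a second director toward B6.

Step 5
Reactants: 8 2-[5-bromo-2-methoxy-4-(propan-2-yloxy)phenyl]-1,3-dioxolane
Product: 11 5-(1,3-dioxolan-2-yl)-4-methoxy-2-(propan-2-yloxy)phenol, via B5 aryllithium 9 (not isolated), via lithium aryltrimethoxyborate 10 (not isolated)
Conditions: n-BuLi, THF, −78 °C; B(OMe)3, −78 °C to rt; then aq. NaOH, 30% H2O2, 0 °C; work-up at pH 7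
Reagents that add atoms: hydrogen peroxide, OO
Why: Bromine–lithium exchange at −78 °C, borylation of the aryllithium and oxidative 1,2-migration of the aryl group from boron to oxygen (boronate oxidation) turn the B5 bromide into the B5 phenol under basic conditions that spare the acetal.

Step 6
Reactants: 11 5-(1,3-dioxolan-2-yl)-4-methoxy-2-(propan-2-yloxy)phenol
Product: 12 5-(1,3-dioxolan-2-yl)-4-methoxy-2-(propan-2-yloxy)phenyl N-(propan-2-yl)carbamate
Conditions: i-PrNCO, Et3N (cat.), CH2Cl2, rt
Reagents that add atoms: isopropyl isocyanate, CC(C)N=C=O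
Why: Base-catalysed addition of the phenol to the isocyanate (carbamoylation) gives the N-isopropyl carbamate, a strong ortho director that can later be removed under mild amine conditions.

Step 7
Reactants: 12 5-(1,3-dioxolan-2-yl)-4-methoxy-2-(propan-2-yloxy)phenyl N-(propan-2-yl)carbamate
Product: 16 3-(1,3-dioxolan-2-yl)-4-methoxy-6-(propan-2-yloxy)-2-(trimethylsilyl)phenyl N-(propan-2-yl)carbamate, via N-silyl carbamate 13 (not isolated), via B6 aryllithium 14 (not isolated), via C,N-bis(trimethylsilyl) carbamate 15 (not isolated)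
Conditions: TMSOTf, TMEDA, Et2O, 0 °C to rt; n-BuLi, TMEDA, −78 °C; TMSCl, −78 °C to rt; MeOH quench, aq. NaHCO3
Reagents that add atoms: chlorotrimethylsilane, C[Si](C)(C)Cl
Why: Directed ortho-metalation: after in situ N-silylation the carbamate at B5 and the dioxolane at B1 both direct n-BuLi/TMEDA to B6 (the other ortho position B4 is substituted and B3 is flanked only by weaker ether directors), the aryllithium is silylated by TMSCl, and methanol cleaves the labile N–Si bond.

Step 8
Reactants: 16 3-(1,3-dioxolan-2-yl)-4-methoxy-6-(propan-2-yloxy)-2-(trimethylsilyl)phenyl N-(propan-2-yl)carbamate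
Product: 18 3-(1,3-dioxolan-2-yl)-4-methoxy-6-(propan-2-yloxy)-2-(trimethylsilyl)phenyl trifluoromethanesulfonate, via silylphenol 17 (not isolated)
Conditions: DBU, Et2NH, MeCN, 40 °C; then PhNTf2, rt to 40 °C
Reagents that add atoms: N-phenylbis(trifluoromethanesulfonimide), O=S(=O)(N(c1ccccc1)S(=O)(=O)C(F)(F)F)C(F)(F)F
Why: DBU deprotonates the carbamate N–H and isopropyl isocyanate is expelled (E1cB carbamate cleavage, the isocyanate being scavenged by Et2NH), and the phenoxide so formed is triflated in the same pot by PhNTf2 (O-sulfonylation), so the silylphenol is never exposed to acid or silica.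

Step 9
Reactants: 18 3-(1,3-dioxolan-2-yl)-4-methoxy-6-(propan-2-yloxy)-2-(trimethylsilyl)phenyl trifluoromethanesulfonate; 19 (2R)-2-methylbutanoic acid
Product: 22 (2R)-1-[3-(1,3-dioxolan-2-yl)-2-hydroxy-4-methoxy-6-(propan-2-yloxy)phenyl]-2-methylbutan-1-one, via aryne 20 (not isolated), via cesium 2-acyloxyaryl anion 21 (not isolated)
Conditions: CsF (4 equiv), 19 (1.2 equiv), THF (0.05 M), sealed tube, 125 °C
Reagents that add atoms: none
Why: Fluoride attacks silicon and triflate leaves, giving the B5–B6 aryne 20; the carboxylate of 19 adds through oxygen to B6 and the resulting B5 aryl anion 21 attacks the neighbouring ester carbonyl through a four-membered alkoxide that opens to the B5 ketone and the B6 phenoxide, so the net result is insertion of the aryne into the C–O bond of the acid. The closest known reaction type is the CsF-mediated aryne insertion into carboxylic acid C–O bonds in hot THF, which gives ortho-hydroxyaryl ketones and with 3-alkoxy arynes places the hydroxyl meta to the alkoxy group. No ring is closed and no stereocentre is formed; the (R) centre of 19 is not a reacting atom and is carried through, its only risk being enolisation of the hindered ketone. The selectivity needed is oxygen at B6 and acyl at B5: the B4 isopropoxy group withdraws inductively and distorts the aryne so that the nucleophile enters at the remote carbon B6 and the charge develops at B5 next to oxygen, which outweighs the steric effect of the dioxolane on B1. The dioxolane oxygens could reach B6 only through a four-membered ring, so the aryne has no internal trap, and hot THF with little free acid favours acyl transfer over proton capture of 21.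

Step 10
Reactants: 22 (2R)-1-[3-(1,3-dioxolan-2-yl)-2-hydroxy-4-methoxy-6-(propan-2-yloxy)phenyl]-2-methylbutan-1-one
Product: 23 2-hydroxy-6-methoxy-3-[(2R)-2-methylbutanoyl]-4-(propan-2-yloxy)benzaldehyde
Conditions: 1 M aq. HCl, THF, rt
Reagents that add atoms: water, O
Why: Acid-catalysed acetal hydrolysis releases the aldehyde, which is stabilised by a hydrogen bond to the B6 hydroxyl, under conditions too mild to enolise the hindered ketone or to touch the aryl ethers.

Step 11
Reactants: 23 2-hydroxy-6-methoxy-3-[(2R)-2-methylbutanoyl]-4-(propan-2-yloxy)benzaldehyde; 4 6-ethyl-4-hydroxy-5-methyl-2H-pyran-2-one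
Product: 25 6-ethyl-4-hydroxy-3-({2-hydroxy-6-methoxy-3-[(2R)-2-methylbutanoyl]-4-(propan-2-yloxy)phenyl}methyl)-5-methyl-2H-pyran-2-one, via 3-arylidene pyran-2,4-dione 24 (not isolated)
Conditions: Hantzsch ester (diethyl 2,6-dimethyl-1,4-dihydropyridine-3,5-dicarboxylate), L-proline (20 mol %), CH2Cl2, rt
Reagents that add atoms: none
Why: Reductive Knoevenagel alkylation: proline-catalysed condensation of the aldehyde with C3 of the 4-hydroxypyranone gives the electrophilic alkylidene 24, which accepts hydride from the Hantzsch ester at the benzylic carbon faster than it adds a second pyranone, so the B1–CH2–C3 bridge forms without a new stereocentre.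

Step 12
Reactants: 25 6-ethyl-4-hydroxy-3-({2-hydroxy-6-methoxy-3-[(2R)-2-methylbutanoyl]-4-(propan-2-yloxy)phenyl}methyl)-5-methyl-2H-pyran-2-one
Product: 26 3-({2,4-dihydroxy-6-methoxy-3-[(2R)-2-methylbutanoyl]phenyl}methyl)-6-ethyl-4-hydroxy-5-methyl-2H-pyran-2-one (CNP0199908.1)
Conditions: BCl3 (1 M in CH2Cl2, 4 equiv), CH2Cl2, −78 to 0 °C; MeOH then water
Reagents that add atoms: none
Why: Lewis-acid ether cleavage: BCl3 cleaves the secondary isopropyl aryl ether at B4 at low temperature through chloride attack on the isopropyl carbon of the boron-bound ether, while the B2 methyl ether, which at this stage has no ortho carbonyl to chelate boron, is left intact and the α-stereocentre is not exposed to base.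

**Compound list**

1 | pentan-3-one | CCC(=O)CC | starting material
2 | malonyl dichloride | O=C(Cl)CC(=O)Cl | starting material
3 | 4-methyl-3,5-dioxoheptanoyl chloride | CCC(=O)C(C)C(=O)CC(=O)Cl | intermediate (not isolated)
4 | 6-ethyl-4-hydroxy-5-methyl-2H-pyran-2-one | CCc1oc(=O)cc(O)c1C | intermediate
5 | 4-hydroxy-2-methoxybenzaldehyde | COc1cc(O)ccc1C=O | starting material
6 | 2-methoxy-4-(propan-2-yloxy)benzaldehyde | COc1cc(OC(C)C)ccc1C=O | intermediate
7 | 5-bromo-2-methoxy-4-(propan-2-yloxy)benzaldehyde | COc1cc(OC(C)C)c(Br)cc1C=O | intermediate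
8 | 2-[5-bromo-2-methoxy-4-(propan-2-yloxy)phenyl]-1,3-dioxolane | COc1cc(OC(C)C)c(Br)cc1C1OCCO1 | intermediate
9 | [5-(1,3-dioxolan-2-yl)-4-methoxy-2-(propan-2-yloxy)phenyl]lithium (B5 aryllithium) | COc1cc(OC(C)C)c([Li])cc1C1OCCO1 | intermediate (not isolated)
10 | lithium [5-(1,3-dioxolan-2-yl)-4-methoxy-2-(propan-2-yloxy)phenyl]trimethoxyborate | [Li+].COc1cc(OC(C)C)c([B-](OC)(OC)OC)cc1C1OCCO1 | intermediate (not isolated)
11 | 5-(1,3-dioxolan-2-yl)-4-methoxy-2-(propan-2-yloxy)phenol | COc1cc(OC(C)C)c(O)cc1C1OCCO1 | intermediate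
12 | 5-(1,3-dioxolan-2-yl)-4-methoxy-2-(propan-2-yloxy)phenyl N-(propan-2-yl)carbamate | COc1cc(OC(C)C)c(OC(=O)NC(C)C)cc1C1OCCO1 | intermediate
13 | 5-(1,3-dioxolan-2-yl)-4-methoxy-2-(propan-2-yloxy)phenyl N-(propan-2-yl)-N-(trimethylsilyl)carbamate | COc1cc(OC(C)C)c(OC(=O)N(C(C)C)[Si](C)(C)C)cc1C1OCCO1 | intermediate (not isolated)
14 | B6-lithiated N-silyl carbamate (lithium at the ring carbon between the carbamate and the dioxolane) | COc1cc(OC(C)C)c(OC(=O)N(C(C)C)[Si](C)(C)C)c([Li])c1C1OCCO1 | intermediate (not isolated)
15 | 3-(1,3-dioxolan-2-yl)-4-methoxy-6-(propan-2-yloxy)-2-(trimethylsilyl)phenyl N-(propan-2-yl)-N-(trimethylsilyl)carbamate | COc1cc(OC(C)C)c(OC(=O)N(C(C)C)[Si](C)(C)C)c([Si](C)(C)C)c1C1OCCO1 | intermediate (not isolated)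
16 | 3-(1,3-dioxolan-2-yl)-4-methoxy-6-(propan-2-yloxy)-2-(trimethylsilyl)phenyl N-(propan-2-yl)carbamate | COc1cc(OC(C)C)c(OC(=O)NC(C)C)c([Si](C)(C)C)c1C1OCCO1 | intermediate
17 | 3-(1,3-dioxolan-2-yl)-4-methoxy-6-(propan-2-yloxy)-2-(trimethylsilyl)phenol | COc1cc(OC(C)C)c(O)c([Si](C)(C)C)c1C1OCCO1 | intermediate (not isolated)
18 | 3-(1,3-dioxolan-2-yl)-4-methoxy-6-(propan-2-yloxy)-2-(trimethylsilyl)phenyl trifluoromethanesulfonate | COc1cc(OC(C)C)c(OS(=O)(=O)C(F)(F)F)c([Si](C)(C)C)c1C1OCCO1 | intermediate
19 | (2R)-2-methylbutanoic acid | CC[C@@H](C)C(=O)O | starting material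
20 | 3-(1,3-dioxolan-2-yl)-4-methoxy-6-(propan-2-yloxy)benzyne (triple bond B5–B6) | COC1=C(C2OCCO2)C#CC(OC(C)C)=C1 | intermediate (not isolated)
21 | cesium 2-[(2R)-2-methylbutanoyloxy]aryl anion (ester oxygen on B6, carbanion at B5) | [Cs+].CC[C@@H](C)C(=O)Oc1[c-]c(OC(C)C)cc(OC)c1C1OCCO1 | intermediate (not isolated)
22 | (2R)-1-[3-(1,3-dioxolan-2-yl)-2-hydroxy-4-methoxy-6-(propan-2-yloxy)phenyl]-2-methylbutan-1-one | CC[C@@H](C)C(=O)c1c(OC(C)C)cc(OC)c(C2OCCO2)c1O | intermediate
23 | 2-hydroxy-6-methoxy-3-[(2R)-2-methylbutanoyl]-4-(propan-2-yloxy)benzaldehyde | CC[C@@H](C)C(=O)c1c(OC(C)C)cc(OC)c(C=O)c1O | intermediate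
24 | 6-ethyl-3-({2-hydroxy-6-methoxy-3-[(2R)-2-methylbutanoyl]-4-(propan-2-yloxy)phenyl}methylidene)-5-methyl-2H-pyran-2,4(3H)-dione (alkene geometry not defined) | CCC1=C(C)C(=O)C(=Cc2c(OC)cc(OC(C)C)c(C(=O)[C@H](C)CC)c2O)C(=O)O1 | intermediate (not isolated)
25 | 6-ethyl-4-hydroxy-3-({2-hydroxy-6-methoxy-3-[(2R)-2-methylbutanoyl]-4-(propan-2-yloxy)phenyl}methyl)-5-methyl-2H-pyran-2-one | CCc1oc(=O)c(Cc2c(OC)cc(OC(C)C)c(C(=O)[C@H](C)CC)c2O)c(O)c1C | intermediate
26 | 3-({2,4-dihydroxy-6-methoxy-3-[(2R)-2-methylbutanoyl]phenyl}methyl)-6-ethyl-4-hydroxy-5-methyl-2H-pyran-2-one | CCc1oc(=O)c(Cc2c(OC)cc(O)c(C(=O)[C@H](C)CC)c2O)c(O)c1C | target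

**Step count**

Total: 12 steps. Longest linear sequence: 11 steps (steps 2 to 12, from 4-hydroxy-2-methoxybenzaldehyde 5); step 1 is a one-step side branch.

**Steps most likely to fail**

Step 9 (aryne insertion). The B5 aryl anion may capture a proton before acyl transfer, so that the reaction stops at the aryl ester. The carboxylate may add in part at B5, the α-centre may enolise in the hot fluoride medium, or the dioxolane may be lost to the acid. Fallback, setting out from acid 19 and pyranone 4 and coming back at target 26, by classical acylphloroglucinol chemistry: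
- 19 would be converted with oxalyl chloride and catalytic DMF into (2R)-2-methylbutanoyl chloride F1.
- Friedel–Crafts acylation of phloroglucinol (Oc1cc(O)cc(O)c1) with F1 and AlCl3 in CH2Cl2/PhNO2 at 0 °C to rt should give (2R)-2-methyl-1-(2,4,6-trihydroxyphenyl)butan-1-one F2.
- The para hydroxyl, the only one not hydrogen-bonded to the ketone, would be methylated with one equivalent of dimethyl sulfate and K2CO3 in acetone to give (2R)-1-(2,6-dihydroxy-4-methoxyphenyl)-2-methylbutan-1-one F3.
- Pyranone 4 and dimethylmethylideneammonium iodide in CHCl3 should give the Mannich base 3-[(dimethylamino)methyl]-6-ethyl-4-hydroxy-5-methyl-2H-pyran-2-one F4. It loses dimethylamine to 6-ethyl-5-methyl-3-methylidene-2H-pyran-2,4(3H)-dione F5, which is captured by one of the two equivalent free ring positions of F3 (Mannich/Michael methylene bridging) to give 26.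
- The symmetry of F3 removes the regiochemical question that the aryne answers in the main route.

Step 7 (ortho-silylation). Deprotonation may occur at B3 between the two ether groups or at the acetal C–H. TMSOTf may open the dioxolane, or the carbamoyl group may migrate to B6 (anionic Fries) before silylation. Fallback, setting out from phenol 11 and coming back at triflate 18, by halogen–metal exchange instead of directed metalation:
- Amine-mediated ortho-bromination (N-bromosuccinimide, i-Pr2NH cat., CH2Cl2, 0 °C) should brominate the only free position ortho to the hydroxyl and give 2-bromo-3-(1,3-dioxolan-2-yl)-4-methoxy-6-(propan-2-yloxy)phenol F6.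
- Hexamethyldisilazane in THF at reflux would give its trimethylsilyl ether F7.
- n-BuLi in THF at −100 to −78 °C would give the B6 aryllithium F8, in which silicon migrates from oxygen to carbon (retro-Brook rearrangement) to leave the lithium salt of silylphenol 17.
- PhNTf2 added to the same flask would give 18.

Step 11 (reductive Knoevenagel). Condensation of the hindered, hydrogen-bonded, electron-rich aldehyde may be slow. The alkylidene may be opened at the lactone by the neighbouring B6 hydroxyl, or a second pyranone may add before hydride transfer. Fallback, setting out from aldehyde 23 (with pyranone 4) and coming back at 25, through an ortho-quinone methide: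
- NaBH4 in MeOH at 0 °C should reduce the aldehyde selectively over the hindered chelated ketone to (2R)-1-[2-hydroxy-3-(hydroxymethyl)-4-methoxy-6-(propan-2-yloxy)phenyl]-2-methylbutan-1-one F9.
- Heating F9 with 4 in toluene at 100 °C, the pyranone acting as the acid, would expel water to the ortho-quinone methide F10.
- Conjugate addition of C3 of 4 to the exocyclic methylene of F10 would give 25.

**Further compounds**

F1 | step 9 | (2R)-2-methylbutanoyl chloride | CC[C@@H](C)C(=O)Cl
F2 | step 9 | (2R)-2-methyl-1-(2,4,6-trihydroxyphenyl)butan-1-one | CC[C@@H](C)C(=O)c1c(O)cc(O)cc1O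
F3 | step 9 | (2R)-1-(2,6-dihydroxy-4-methoxyphenyl)-2-methylbutan-1-one | CC[C@@H](C)C(=O)c1c(O)cc(OC)cc1O
F4 | step 9 | 3-[(dimethylamino)methyl]-6-ethyl-4-hydroxy-5-methyl-2H-pyran-2-one | CCc1oc(=O)c(CN(C)C)c(O)c1C
F5 | step 9 | 6-ethyl-5-methyl-3-methylidene-2H-pyran-2,4(3H)-dione | CCC1=C(C)C(=O)C(=C)C(=O)O1
F6 | step 7 | 2-bromo-3-(1,3-dioxolan-2-yl)-4-methoxy-6-(propan-2-yloxy)phenol | COc1cc(OC(C)C)c(O)c(Br)c1C1OCCO1
F7 | step 7 | [2-bromo-3-(1,3-dioxolan-2-yl)-4-methoxy-6-(propan-2-yloxy)phenoxy]trimethylsilane | COc1cc(OC(C)C)c(O[Si](C)(C)C)c(Br)c1C1OCCO1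
F8 | step 7 | {2-(1,3-dioxolan-2-yl)-3-methoxy-5-(propan-2-yloxy)-6-[(trimethylsilyl)oxy]phenyl}lithium | COc1cc(OC(C)C)c(O[Si](C)(C)C)c([Li])c1C1OCCO1
F9 | step 11 | (2R)-1-[2-hydroxy-3-(hydroxymethyl)-4-methoxy-6-(propan-2-yloxy)phenyl]-2-methylbutan-1-one | CC[C@@H](C)C(=O)c1c(OC(C)C)cc(OC)c(CO)c1O
F10 | step 11 | 3-methoxy-6-methylidene-2-[(2R)-2-methylbutanoyl]... ortho-quinone methide: 4-methoxy-5-methylidene-1-[(2R)-2-methylbutanoyl]-2-(propan-2-yloxy)cyclohexa-1,3-dien-6-one | CC[C@@H](C)C(=O)C1=C(OC(C)C)C=C(OC)C(=C)C1=O
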